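The earlier eta run has twice the reagent of the delta run, which is the flask asked about, followed so far. I measure the loss of starting material as L, the logarithm of charged over remaining amount, the scale on which a pseudo-first-order loss runs straight. In the first hour L reaches 0.272 in eta against 0.123 in delta, twice as much, so I take the pace of L to follow the reagent.

the same everywhere: starting material 0.12 M
- delta: partner 1.2 equiv; reagent 2 equiv; the very flask that is asked about, followed so far
- eta: partner 1.2 equiv; reagent 4 equiv; run made earlier
- flask: partner 1.20 equiv; reagent 2.00 equiv; time 4.0 h

- delta (time / min: starting material / %, target / %): 8.00: 98.1, 0.5; 25.0: 95.2, 0.4; 40.0: 90.4, 0; 60.0: 88.4, 1.0; 90.0: 83.4, 2.7; 120: 79.7, 2.8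
- eta (time / min: starting material / %, target / %): 15.0: 92.8, 0; 30.0: 87.2, 0.6; 50.0: 79.8, 2.0; 60.0: 76.2, 1.8; 80.0: 71.4, 3.1; 90.0: 68.3, 3.6

(scatter of a reading: 0.5 percentage points)



1. amount of starting material in percent of the starting material charged, at 50 min, 2.0 h and 4.0 h

In delta, L stands at 0.227 after the second hour. My rule is the carry-over c, the loss of one hour divided by the loss of the hour before, here 0.840. It is a soft reading, given a scatter of 0.5 percentage points per point. If c holds, the hourly losses form a shrinking series, and the sum of that series, 0.772, is the end state this rule gives: 46.2% starting material.

The ladder in delta then climbs in time. The pace halves in 3.98 h. Starting material at its first-hour pace halves in 5.62 h, which is slower, so on this rule the pace fades first. Target, at 2.8% after 120 min, is slower still: at that pace the whole charge takes 71.4 h. So in delta 17.5% of the charge stands by 120 min in forms I do not read.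

For 50 min, 2.0 h and 4.0 h my reckoning gives 90.1%, 79.7% and 67.9%. The forecast says 90.3%, 80% and 64.5%, with the slowing read as “That fits depletion of reagent, and perhaps partner, or mild inhibition”, and at the last point it lies below mine.

The flask gives 89.6%, 80.2% and 70.1%.

    starting material + reagent → open intermediate (k = 0.0110 /M/min)
    reagent + partner → second intermediate (k = 0.0520 /M/min)
    open intermediate + second intermediate → target (k = 0.0380 /M/min)
    2 open intermediate → homo product (k = 0.00110 /M/min)
    target ⇌ isomer of the product (K = 2.90, k = 0.00370 /min)

At 4.00 h its reagent stands at 36.2% of charge, less than the starting material at 70.1%, while c puts the pace at 49.8% of its start. Carried to 8.00 h, c gives 56.0% starting material, and the flask holds 58.3%. At 40.0 h it holds 32.1%, below the 46.2% reckoned from c, with 6.34% of its reagent left.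

The data were computed for substances that don't exist; noise was put on by code.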